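**Plan**
- Retrosynthesis: after removing two silyl ethers, the benzo ring is cut at C5–C6 and C7–C7a. This leads back to a 2-furyl diazomethyl ketone that carries a vinyl group on the neighbouring furan carbon.
- Enabling feature: the benzo ring (C3a, C4, C5, C6, C7, C7a) carries only the C6 hydroxyl. C6 is the ketene carbon of a 2-furylketene, C7 its CH, and C4–C5 the vinyl group on furan C3.
- The diazoketone is traced to a 2-furoate whose C3–H becomes the vinyl group via an iodide. The furan is cut by Paal–Knorr to a 1,4-dicarbonyl, made from the ring A propiophenone and ethyl bromopyruvate.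
- Ring A comes from 2,4,6-trihydroxypropiophenone by C-prenylation, silylation of two hydroxyls and methylation of the third.
- Forward order: ring A substitution, then the furan ring, then the benzo ring (photo-Wolff rearrangement and six-electron closure), then desilylation.
- Stereochemistry: the target has no stereocentre; the one racemic centre (in 7) is erased when the furan forms.

Key step: step 10

Assumption: in step 2 the hydroxyl flanked by the acyl and prenyl groups (hydrogen-bonded to the ketone and doubly ortho-substituted) is taken to be the one that resists silylation. Triisopropylsilyl ethers are used because they tolerate the enolate, magnesiation and ester-cleavage steps.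

In the names below, "Ar" stands for the ring A group 2-methoxy-3-(3-methylbut-2-en-1-yl)-4,6-bis(triisopropylsilyloxy)phenyl.

**Step 1**
Reactants: 1 1-(2,4,6-trihydroxyphenyl)propan-1-one; 2 prenyl bromide (1-bromo-3-methylbut-2-ene)
Product: 3 1-[2,4,6-trihydroxy-3-(3-methylbut-2-en-1-yl)phenyl]propan-1-one
Conditions: DBU (1.1 equiv), 2 (1.0 equiv), THF, 0 °C to rt
Reagents that add atoms: none
Why: C-prenylation of an acylphloroglucinol through its phenoxide (Friedel–Crafts-type C-alkylation) should give a single mono-prenyl isomer because the two free ring positions of 1 are equivalent.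

**Step 2**
Reactants: 3
Product: 4 1-[2-hydroxy-3-(3-methylbut-2-en-1-yl)-4,6-bis(triisopropylsilyloxy)phenyl]propan-1-one
Conditions: i-Pr3SiCl (2.2 equiv), imidazole, DMF, rt to 40 °C
Reagents that add atoms: triisopropylsilyl chloride, CC(C)[Si](Cl)(C(C)C)C(C)C
Why: Regioselective phenol silylation, in which the bulky chloride should take the para hydroxyl and the less hindered ortho hydroxyl and leave the chelated hydroxyl between acyl and prenyl free.

**Step 3**
Reactants: 4
Product: 5 1-[2-methoxy-3-(3-methylbut-2-en-1-yl)-4,6-bis(triisopropylsilyloxy)phenyl]propan-1-one (Ar–CO–CH2CH3)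
Conditions: NaH (1.1 equiv), MeI, DMF, 0 °C to rt
Reagents that add atoms: iodomethane, CI
Why: Williamson O-methylation of the sodium phenoxide should be clean because both silyl ethers are meta to the phenoxide and cannot migrate to it.

**Step 4**
Reactants: 5; 6 ethyl bromopyruvate (ethyl 3-bromo-2-oxopropanoate)
Product: 7 ethyl 5-Ar-4-methyl-2,5-dioxopentanoate (racemic)
Conditions: LiN(SiMe3)2, THF, −78 °C; then 6, −78 to 0 °C
Reagents that add atoms: none
Why: SN2 alkylation of the lithium enolate at the primary carbon of an α-bromoketone is the usual route to 1,4-dicarbonyls; the ketone can enolise only toward its ethyl group, and aldol addition of this hindered enolate to the keto group of 6 should be reversible while bromide loss is not.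

**Step 5**
Reactants: 7
Product: 8 ethyl 5-Ar-4-methylfuran-2-carboxylate
Conditions: PPTS (20 mol %), toluene, 4 Å molecular sieves, 80–90 °C
Reagents that add atoms: none
Why: Paal–Knorr cyclodehydration of the 1,4-dicarbonyl should proceed under this mild acid, which spares the prenyl group and the silyl ethers.

**Step 6**
Reactants: 8
Product: 10 ethyl 5-Ar-3-iodo-4-methylfuran-2-carboxylate, via furylmagnesium chloride 9 (not isolated)
Conditions: TMPMgCl·LiCl (1.3 equiv), THF, −20 °C; then iodine, −78 °C to 0 °C; aq. Na2S2O3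
Reagents that add atoms: TMPMgCl·LiCl, CC1(C)CCCC(C)(C)N1[Mg]Cl.[Li+].[Cl-]; iodine, [I][I]
Why: Ester-directed ortho-magnesiation with a hindered magnesium amide followed by iodinolysis should occur at the only furan C–H; the lone ring A C–H is shielded by two non-directing silyloxy groups, and no electrophilic halogenating agent meets the electron-rich arene or the prenyl alkene.

**Step 7**
Reactants: 10
Product: 11 ethyl 3-ethenyl-5-Ar-4-methylfuran-2-carboxylate
Conditions: Bu3SnCH=CH2 (1.3 equiv), Pd(PPh3)4 (5 mol %), DMF, 80 °C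
Reagents that add atoms: tributyl(vinyl)stannane, C=C[Sn](CCCC)(CCCC)CCCC
Why: Stille coupling of a heteroaryl iodide runs without base or fluoride, so the aryl silyl ethers should survive.

**Step 8**
Reactants: 11
Product: 12 3-ethenyl-5-Ar-4-methylfuran-2-carboxylic acid
Conditions: Me3SnOH (4 equiv), 1,2-dichloroethane, 80 °C; then cold 0.1 M aq. HCl wash
Reagents that add atoms: trimethyltin hydroxide, C[Sn](C)(C)O
Why: Trimethyltin hydroxide cleaves the ester under neutral conditions, avoiding aqueous hydroxide that could strip the aryl silyl ethers.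

**Step 9**
Reactants: 12
Product: 14 2-diazo-1-(3-ethenyl-5-Ar-4-methylfuran-2-yl)ethan-1-one, via furoyl chloride 13 (not isolated)
Conditions: 1-chloro-N,N,2-trimethylprop-1-en-1-amine (1.2 equiv), CH2Cl2, 0 °C to rt; then Me3SiCHN2 (2 equiv), MeCN/THF, 0 °C, dark
Reagents that add atoms: 1-chloro-N,N,2-trimethylprop-1-en-1-amine, CC(C)=C(Cl)N(C)C; (trimethylsilyl)diazomethane, C[Si](C)(C)C=[N+]=[N-]
Why: Neutral acid chloride formation with the α-chloroenamine followed by C-acylation of the silyl diazomethane (first half of an Arndt–Eistert sequence) should give the diazomethyl ketone without acid that could harm the vinylfuran or prenyl group.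

**Step 10**
Reactants: 14
Product: 17 2-Ar-3-methyl-1-benzofuran-6-ol, via furylketene 15 (not isolated), via 5H-benzofuran-6-one 16 (not isolated)
Conditions: hν (365 nm), dry degassed toluene (0.005 M), 25 °C; then 80 °C in the dark
Reagents that add atoms: none
Why: Excitation of the s-Z diazoketone expels dinitrogen with concerted 1,2-shift of furan C2 to the diazo carbon (Wolff rearrangement, forming C7a–C7) to give 2-furylketene 15, in which the ketene C=C, the furan C2=C3 bond and the vinyl group form a 1,3,5-hexatriene held cis by the ring. Thermal disrotatory six-electron electrocyclisation then joins the vinyl terminus to the ketene carbonyl carbon (C5–C6) and closes the six-membered benzo ring as 5H-benzofuran-6-one 16, whose enolisation restores the furan and gives phenol 17. The closest known reaction type is the last stage of the Danheiser benzannulation, together with the Wolff rearrangement of dienoyl diazomethanes to phenols, where a photochemically formed dienylketene closes and tautomerises in the same way. No stereocentre is formed. The step needs position selectivity and chemoselectivity: the hydroxyl can only appear at C6 because the former acyl carbon becomes C6, the s-Z conformation of the heteroaryl diazoketone favours furyl migration over carbene capture by the neighbouring vinyl group, and high dilution in a dry non-nucleophilic solvent keeps the ketene from dimerising or acylating phenol already formed.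

**Step 11**
Reactants: 17
Product: 18 glycybenzofuran, 2-[4,6-dihydroxy-2-methoxy-3-(3-methylbut-2-en-1-yl)phenyl]-3-methyl-1-benzofuran-6-ol
Conditions: Bu4NF (2.5 equiv), AcOH (2.5 equiv), THF, 0 °C
Reagents that add atoms: none
Why: Fluoride cleavage of the two aryl silyl ethers, buffered with acetic acid, should release the phenols without exposing the prenylated resorcinol to strong base or acid.

**Compound list**
1 | 1-(2,4,6-trihydroxyphenyl)propan-1-one | CCC(=O)c1c(O)cc(O)cc1O | starting material
2 | prenyl bromide | CC(C)=CCBr | starting material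
3 | 1-[2,4,6-trihydroxy-3-(3-methylbut-2-en-1-yl)phenyl]propan-1-one | CCC(=O)c1c(O)c(CC=C(C)C)c(O)cc1O | intermediate
4 | 1-[2-hydroxy-3-(3-methylbut-2-en-1-yl)-4,6-bis(triisopropylsilyloxy)phenyl]propan-1-one | CCC(=O)c1c(O)c(CC=C(C)C)c(O[Si](C(C)C)(C(C)C)C(C)C)cc1O[Si](C(C)C)(C(C)C)C(C)C | intermediate
5 | 1-[2-methoxy-3-(3-methylbut-2-en-1-yl)-4,6-bis(triisopropylsilyloxy)phenyl]propan-1-one | CCC(=O)c1c(OC)c(CC=C(C)C)c(O[Si](C(C)C)(C(C)C)C(C)C)cc1O[Si](C(C)C)(C(C)C)C(C)C | intermediate
6 | ethyl bromopyruvate | CCOC(=O)C(=O)CBr | starting material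
7 | ethyl 5-Ar-4-methyl-2,5-dioxopentanoate (racemic) | CCOC(=O)C(=O)CC(C)C(=O)c1c(OC)c(CC=C(C)C)c(O[Si](C(C)C)(C(C)C)C(C)C)cc1O[Si](C(C)C)(C(C)C)C(C)C | intermediate
8 | ethyl 5-Ar-4-methylfuran-2-carboxylate | CCOC(=O)c1cc(C)c(o1)-c1c(OC)c(CC=C(C)C)c(O[Si](C(C)C)(C(C)C)C(C)C)cc1O[Si](C(C)C)(C(C)C)C(C)C | intermediate
9 | [5-Ar-2-(ethoxycarbonyl)-4-methylfuran-3-yl]magnesium chloride (LiCl complex) | CCOC(=O)c1oc(c(C)c1[Mg]Cl)-c1c(OC)c(CC=C(C)C)c(O[Si](C(C)C)(C(C)C)C(C)C)cc1O[Si](C(C)C)(C(C)C)C(C)C | intermediate
10 | ethyl 5-Ar-3-iodo-4-methylfuran-2-carboxylate | CCOC(=O)c1oc(c(C)c1I)-c1c(OC)c(CC=C(C)C)c(O[Si](C(C)C)(C(C)C)C(C)C)cc1O[Si](C(C)C)(C(C)C)C(C)C | intermediate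
11 | ethyl 3-ethenyl-5-Ar-4-methylfuran-2-carboxylate | CCOC(=O)c1oc(c(C)c1C=C)-c1c(OC)c(CC=C(C)C)c(O[Si](C(C)C)(C(C)C)C(C)C)cc1O[Si](C(C)C)(C(C)C)C(C)C | intermediate
12 | 3-ethenyl-5-Ar-4-methylfuran-2-carboxylic acid | OC(=O)c1oc(c(C)c1C=C)-c1c(OC)c(CC=C(C)C)c(O[Si](C(C)C)(C(C)C)C(C)C)cc1O[Si](C(C)C)(C(C)C)C(C)C | intermediate
13 | 3-ethenyl-5-Ar-4-methylfuran-2-carbonyl chloride | ClC(=O)c1oc(c(C)c1C=C)-c1c(OC)c(CC=C(C)C)c(O[Si](C(C)C)(C(C)C)C(C)C)cc1O[Si](C(C)C)(C(C)C)C(C)C | intermediate
14 | 2-diazo-1-(3-ethenyl-5-Ar-4-methylfuran-2-yl)ethan-1-one | [N-]=[N+]=CC(=O)c1oc(c(C)c1C=C)-c1c(OC)c(CC=C(C)C)c(O[Si](C(C)C)(C(C)C)C(C)C)cc1O[Si](C(C)C)(C(C)C)C(C)C | intermediate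
15 | 2-(3-ethenyl-5-Ar-4-methylfuran-2-yl)ethenone (furylketene) | O=C=Cc1oc(c(C)c1C=C)-c1c(OC)c(CC=C(C)C)c(O[Si](C(C)C)(C(C)C)C(C)C)cc1O[Si](C(C)C)(C(C)C)C(C)C | intermediate
16 | 2-Ar-3-methyl-1-benzofuran-6(5H)-one | O=C1CC=C2C(C)=C(OC2=C1)c1c(OC)c(CC=C(C)C)c(O[Si](C(C)C)(C(C)C)C(C)C)cc1O[Si](C(C)C)(C(C)C)C(C)C | intermediate
17 | 2-Ar-3-methyl-1-benzofuran-6-ol | Cc1c(oc2cc(O)ccc12)-c1c(OC)c(CC=C(C)C)c(O[Si](C(C)C)(C(C)C)C(C)C)cc1O[Si](C(C)C)(C(C)C)C(C)C | intermediate
18 | glycybenzofuran | COc1c(CC=C(C)C)c(O)cc(O)c1-c1oc2cc(O)ccc2c1C | target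

**Step count**
Total steps: 11. Longest linear sequence: 11 steps (1 to 18).

**Steps most likely to fail**

Step 4. The enolate may add to the keto carbonyl of 6 (aldol, then epoxide closure), or be quenched by proton transfer from the acidic CH2Br group, faster than it displaces bromide. The fallback sets out from 5 and builds the carboxyl carbon on after the furan is made. The lithium enolate of 5 would be alkylated with ethyl bromoacetate, which has no competing keto group, to give ethyl 4-Ar-3-methyl-4-oxobutanoate F1. i-Bu2AlH at −78 °C should reduce the ester, not the doubly ortho-substituted aryl ketone, to 4-Ar-3-methyl-4-oxobutanal F2. PPTS in warm toluene would close this to 2-Ar-3-methylfuran F3 (Paal–Knorr). Lithiation of the free α-position with n-BuLi in THF and quenching with ethyl chloroformate comes back to the route at 8.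

Step 10. Light may degrade the vinylfuran chromophore, the carbene or diazo group may be intercepted by the neighbouring vinyl group, and the ketene may acylate phenol already formed, so that ring closure is outrun. The fallback sets out from 14 and separates homologation from ring closure. Rearrangement catalysed by silver benzoate (AgOCOPh) and Et3N in methanol in the dark would trap the ketene at once as methyl 2-(3-ethenyl-5-Ar-4-methylfuran-2-yl)acetate F4. Me3SnOH would give 2-(3-ethenyl-5-Ar-4-methylfuran-2-yl)acetic acid F5. The α-chloroenamine of step 9 would give 2-(3-ethenyl-5-Ar-4-methylfuran-2-yl)acetyl chloride F6. Slow addition of F6 to Et3N in toluene at 80 °C would generate ketene 15 thermally by dehydrochlorination, and 15 closes through 16 to come back to the route at 17.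

Step 2. The second silyl group may go onto the hydroxyl next to the prenyl group, or silylation may stop or overrun, which would put the methyl ether in the wrong place. The fallback sets out from 1 and fixes the position by construction. Bis-silylation of unprenylated 1 (i-Pr3SiCl, imidazole) leaves only the chelated hydroxyl and gives 1-[2-hydroxy-4,6-bis(triisopropylsilyloxy)phenyl]propan-1-one F7. Tsuji–Trost O-alkylation with tert-butyl 2-methylbut-3-en-2-yl carbonate and Pd(PPh3)4 would give 1-[2-(2-methylbut-3-en-2-yloxy)-4,6-bis(triisopropylsilyloxy)phenyl]propan-1-one F8. Aromatic Claisen rearrangement (N,N-diethylaniline, heat) can deliver the prenyl group only to the one free ortho carbon, and so comes back to the route at 4.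

**Further compounds**
F1 | step 4 | ethyl 4-Ar-3-methyl-4-oxobutanoate | CCOC(=O)CC(C)C(=O)c1c(OC)c(CC=C(C)C)c(O[Si](C(C)C)(C(C)C)C(C)C)cc1O[Si](C(C)C)(C(C)C)C(C)C
F2 | step 4 | 4-Ar-3-methyl-4-oxobutanal | O=CCC(C)C(=O)c1c(OC)c(CC=C(C)C)c(O[Si](C(C)C)(C(C)C)C(C)C)cc1O[Si](C(C)C)(C(C)C)C(C)C
F3 | step 4 | 2-Ar-3-methylfuran | Cc1ccoc1-c1c(OC)c(CC=C(C)C)c(O[Si](C(C)C)(C(C)C)C(C)C)cc1O[Si](C(C)C)(C(C)C)C(C)C
F4 | step 10 | methyl 2-(3-ethenyl-5-Ar-4-methylfuran-2-yl)acetate | COC(=O)Cc1oc(c(C)c1C=C)-c1c(OC)c(CC=C(C)C)c(O[Si](C(C)C)(C(C)C)C(C)C)cc1O[Si](C(C)C)(C(C)C)C(C)C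
F5 | step 10 | 2-(3-ethenyl-5-Ar-4-methylfuran-2-yl)acetic acid | OC(=O)Cc1oc(c(C)c1C=C)-c1c(OC)c(CC=C(C)C)c(O[Si](C(C)C)(C(C)C)C(C)C)cc1O[Si](C(C)C)(C(C)C)C(C)C
F6 | step 10 | 2-(3-ethenyl-5-Ar-4-methylfuran-2-yl)acetyl chloride | ClC(=O)Cc1oc(c(C)c1C=C)-c1c(OC)c(CC=C(C)C)c(O[Si](C(C)C)(C(C)C)C(C)C)cc1O[Si](C(C)C)(C(C)C)C(C)C
F7 | step 2 | 1-[2-hydroxy-4,6-bis(triisopropylsilyloxy)phenyl]propan-1-one | CCC(=O)c1c(O)cc(O[Si](C(C)C)(C(C)C)C(C)C)cc1O[Si](C(C)C)(C(C)C)C(C)C
F8 | step 2 | 1-[2-(2-methylbut-3-en-2-yloxy)-4,6-bis(triisopropylsilyloxy)phenyl]propan-1-one | CCC(=O)c1c(OC(C)(C)C=C)cc(O[Si](C(C)C)(C(C)C)C(C)C)cc1O[Si](C(C)C)(C(C)C)C(C)C
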